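**Compound numbers used throughout:** 1 3,4-dibromoaniline; 2 hemiaminal ether (not isolated); 3 3,4-dibromo-N-methylaniline; 4 propiolic acid; 5 dimethylamine; 6 propiolamide (not isolated); 7 β-(dimethylamino)acrylanilide; 8 3-aminomethylidene oxindole; 9 iminium salt (not isolated); 10 target.

## Analysis of the target

Target 10 is an indole: a pyrrole ring (N1, C2, C3, C3a, C7a) fused to a benzene ring (C3a, C4, C5, C6, C7, C7a). It carries CH3 on N1, Br on C2, CHO on C3 and Br on C5 and C6. It has no stereocentre and no stereogenic double bond, so the whole problem is regiochemistry and functional-group tolerance.

On the benzene ring two adjacent bromines (C5, C6) sit between two free positions (C4, C7). Four positions of similar reactivity make late electrophilic bromination untrustworthy, so this pattern should come from a building block.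

C2(Br)=C3–CH=O is a vinylogous acyl bromide. The C2–Br bond is open to addition–elimination by amines, hydroxide and alkoxides. The three C–Br bonds rule out organolithium reagents, dissolving metals, hydrogenolysis and phosphine-ligated zerovalent palladium at high temperature, so C2–Br cannot be installed late by lithiation.

The feature that invites the key move is the C3–C3a bond. Both carbons are donors: C3a is an arene carbon ortho to N1, and C3 is the α-carbon of a C2 carbonyl, or the β-carbon of an enamine once the future formyl carbon is attached as an aminomethylidene group. The bond can therefore be made by removing two hydrogens, which closes the five-membered ring at carbon. The C2(Br)=C3–CH=O unit is also the imprint of such a C2 lactam carbonyl next to a C3 aminomethylidene group, so the ring can be built one oxidation state below the indole and aromatised in the last step.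

## Retrosynthetic reasoning

**10 ⇒ 9 ⇒ 8 (C2–Br and the aldehyde oxygen).** The C2–Br bond and the C=O of the aldehyde are cut first. Their natural precursor is the vinylogous amide N1–C2(=O)–C3=CH–N of 8. In the forward direction an oxophilic bromophosphorus reagent turns the lactam oxygen of 8 into a leaving group, bromide takes its place at C2 with aromatisation to iminium salt 9, and water releases 10. This is cut here because it installs C2–Br without electrophilic bromination (which would touch C4 or C7) and without a carbanion at C2. The gain is that the five-membered ring may be built at the lactam level, where C3 is a donor carbon.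

**8 ⇒ 7 (C3–C3a, the key disconnection).** The five-membered ring of 8 is opened at C3–C3a and not at N1–C7a or N1–C2. This leads to the acyclic anilide 7, in which every atom of 10 except the C2 bromine is already present and both bromines sit on the aniline part. The forward reaction has to join two C–H carbons of like (donor) polarity under oxidation. It must choose the ortho carbon flanked by hydrogen over the one flanked by bromine, and it must leave the C–Br bonds alone.

**7 ⇒ 6 + 5 (enamine C–N bond).** The dimethylamino group of 7 is cut from the β-carbon. Conjugate addition of 5 to the ynamide 6 forms this bond without a reagent or a by-product. The amine makes the α-carbon nucleophilic for the key step, blocks C3 of 8 against further oxidation, and becomes the leaving group in the last step.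

**6 ⇒ 3 + 4 (amide C–N bond).** The amide bond of 6 is cut to the secondary aniline 3 and the three-carbon acid 4. Carbon C1 of 4 becomes C2 of the indole, C2 becomes C3 and C3 becomes the formyl carbon. The forward reaction is a carbodiimide coupling; 6 need not be isolated.

**3 ⇒ 2 ⇒ 1 (N1–CH3 bond).** The N-methyl group is cut last. It is installed first in the forward direction, because a secondary N-methyl anilide prefers the rotamer that holds the aryl ring next to the acyl chain, which the ring closure needs. Reductive methylation of 1 by way of hemiaminal ether 2 stops cleanly at the secondary amine.

## Alternatives that were turned down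

**Alternative 1:** (the textbook route) Disconnection: the C5–Br and C6–Br bonds, no skeletal bond. Forward: Vilsmeier–Haack–Arnold bromoformylation of 1-methylindolin-2-one A1 to 2-bromo-1-methylindole-3-carbaldehyde A2, then twofold electrophilic bromination of A2 as the key step to give 10. Turned down because the pattern would rest on two consecutive electrophilic substitutions on a benzene ring deactivated by the vinylogous formamide. N1 directs to C5 and C7, while the acceptor at C3 deactivates C4 and C6. The second bromine would have to enter at C6, next to the first one and against both effects, while C7 stays open. The by-products would be constitutional isomers with the same formula and almost the same polarity. The route is two steps, but the one selectivity the target demands is left to chance and the key step forms no skeletal bond.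

**Alternative 2:** Disconnection: N1–C7a and C3–C3a at once, which uses the local symmetry of the 4,5-dibromo-1,2-phenylene unit. Forward: formal [3+2] annulation of the C2v-symmetric 4,5-dibromobenzyne A3 with methyl 2-(methylamino)-2-oxoacetate A4. The amide nitrogen adds to the aryne and the aryl anion closes on the ester, giving 5,6-dibromo-1-methylisatin A5. Wolff–Kishner reduction would give 5,6-dibromo-1-methylindolin-2-one A6, and bromoformylation would give 10. The regiochemistry of the bromines cannot go wrong, which is the attraction. Turned down on step economy and compatibility:
- A3 is available in one step only from 1,2,4,5-tetrabromobenzene A7 by halogen–lithium exchange, and the alkyllithium would destroy the electrophilic partner A4.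
- The fluoride-triggered precursor 4,5-dibromo-2-(trimethylsilyl)phenyl trifluoromethanesulfonate A8 needs three to four steps of its own.
- The C3 carbonyl of A5 has to be removed again.
The way to the precursor costs more than the annulation wins.

**Alternative 3:** Disconnection: C3–C3a as in the chosen route, but by polar chemistry. Forward: Stollé-type Friedel–Crafts closure of 2-chloro-N-(3,4-dibromophenyl)-N-methylacetamide A9 (from 3) with a strong Lewis acid in the melt to give A6, then bromoformylation to 10. Turned down for three reasons:
- The ring carries two bromines and an amide nitrogen that is tied up by the Lewis acid, so forcing conditions are needed.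
- Under those conditions aryl bromides migrate and disproportionate through arenium ions.
- Attack at either ortho carbon places the positive charge on the same atoms (the N-bearing carbon and the bromine-bearing C3 of the aniline ring), so there is no electronic bias and only a weak steric one between the 5,6- and the 4,5-dibromo series.

Key step: step 3

Remark: 10 is achiral. The only stereo-elements on the way are the E double bond of 7 and the exocyclic double bond of 8. The latter is expected as an E/Z mixture and is written without geometry, because both isomers give 9.

## Route

Step 1
Reactants: 1 3,4-dibromoaniline
Product: 3 3,4-dibromo-N-methylaniline, via N-(methoxymethyl)-3,4-dibromoaniline 2 (not isolated)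
Conditions: NaOMe, (CH2O)n, MeOH, reflux; then NaBH4, 0 °C to reflux
Reagents that add atoms: formaldehyde (as paraformaldehyde), C=O; methanol, CO (its methoxy group is carried by 2 only)
Why: Reductive N-monomethylation: in NaOMe/MeOH the aniline condenses with formaldehyde to hemiaminal ether 2, which NaBH4 reduces to the secondary amine. Under basic conditions 3 forms no iminium ion, so a second methylation is not expected, and the aryl bromides are inert to borohydride.

Step 2
Reactants: 3 3,4-dibromo-N-methylaniline; 4 propiolic acid; 5 dimethylamine
Product: 7 (E)-N-(3,4-dibromophenyl)-3-(dimethylamino)-N-methylprop-2-enamide, via N-(3,4-dibromophenyl)-N-methylprop-2-ynamide 6 (not isolated)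
Conditions: DCC, CH2Cl2, 0 °C to rt; then 5 (2 M in THF), 0 °C to rt
Reagents that add atoms: none
Why: Carbodiimide amide coupling of the secondary aniline with activated propiolic acid gives ynamide 6. The secondary amine 5 then undergoes conjugate addition to the electron-poor triple bond in the same flask and should give the thermodynamically favoured E push–pull enamine 7.

Step 3
Reactants: 7 (E)-N-(3,4-dibromophenyl)-3-(dimethylamino)-N-methylprop-2-enamide
Product: 8 5,6-dibromo-3-[(dimethylamino)methylidene]-1-methyl-1,3-dihydro-2H-indol-2-one (E/Z mixture)
Conditions: Pd(OAc)2 (10 mol %), Cu(OAc)2 (2.2 equiv), K2CO3 (2.2 equiv), 4 Å MS, DMF, 90 °C, argon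
Reagents that add atoms: none
Why: Intramolecular cross-dehydrogenative coupling of two donor carbons under catalysis by divalent palladium: electrophilic palladation of the enamine β-carbon of 7 (the future C3) gives an α-palladated vinylogous amide, acetate-assisted concerted metalation–deprotonation of an anilide ortho C–H gives a six-membered palladacycle, C–C reductive elimination closes the lactam ring of 8, and Cu(OAc)2 returns zerovalent palladium to the divalent state. The closest known reaction types are the oxidative cyclisation of N-aryl enaminones to indoles with Pd(OAc)2/Cu(OAc)2 and the oxidative closure of N-alkyl-N-arylacrylamides to 3-alkylidene oxindoles by aromatic C–H alkenylation; 7 is such an acrylamide, made more nucleophilic at the α-carbon by its β-amino group. Mode of closure: the five-membered ring N1–C2–C3–C3a–C7a is closed at C3–C3a, formally a 5-exo-trig attack of the arene carbon on the acrylamide α-carbon, helped by the N-methyl anilide rotamer that holds the aryl ring next to the acyl chain. No stereocentre is formed, and the exocyclic double bond may equilibrate between E and Z without consequence because step 4 removes this element. The first selectivity needed is C–H cleavage at the ortho carbon flanked by hydrogen and not at the one flanked by bromine, so that the bromines end on C5 and C6; base-assisted metalation is sensitive to an ortho bromine, and closure at the hindered carbon would force a C4 bromine into the plane of the C3 aminomethylidene group, a peri clash that the 5,6-isomer is free of. The second selectivity is that the aryl C–Br bonds stay untouched, which is expected because divalent palladium does not add to them and phosphine-free zerovalent palladium is reoxidised by the excess of Cu(OAc)2; K2CO3 and the sieves keep the enamine from acid-promoted hydrolysis.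

Step 4
Reactants: 8 5,6-dibromo-3-[(dimethylamino)methylidene]-1-methyl-1,3-dihydro-2H-indol-2-one
Product: 10 2,5,6-tribromo-1-methylindole-3-carbaldehyde, via iminium dibromophosphate 9 (not isolated)
Conditions: POBr3 (1.3 equiv), ClCH2CH2Cl, 0 to 70 °C; then ice-water, NaHCO3 to pH 6–7
Reagents that add atoms: phosphoryl bromide POBr3, O=P(Br)(Br)Br; water, O
Why: Second half of a Vilsmeier–Haack–Arnold haloformylation: the vinylogous amide oxygen of 8 is phosphorylated, bromide displaces the dibromophosphate at C2 by addition–elimination with aromatisation to the indole, and hydrolysis of iminium salt 9 should give the aldehyde. The aryl bromides are inert, and the work-up is kept at pH 6–7 so that the liberated amine stays protonated and cannot displace the activated C2 bromide.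

## Compound list

1 | 3,4-dibromoaniline | Nc1ccc(Br)c(Br)c1 | starting material
2 | N-(methoxymethyl)-3,4-dibromoaniline | COCNc1ccc(Br)c(Br)c1 | intermediate
3 | 3,4-dibromo-N-methylaniline | CNc1ccc(Br)c(Br)c1 | intermediate
4 | propiolic acid (prop-2-ynoic acid) | C#CC(=O)O | starting material
5 | dimethylamine | CNC | starting material
6 | N-(3,4-dibromophenyl)-N-methylprop-2-ynamide | C#CC(=O)N(C)c1ccc(Br)c(Br)c1 | intermediate
7 | (E)-N-(3,4-dibromophenyl)-3-(dimethylamino)-N-methylprop-2-enamide | CN(C)/C=C/C(=O)N(C)c1ccc(Br)c(Br)c1 | intermediate
8 | 5,6-dibromo-3-[(dimethylamino)methylidene]-1-methyl-1,3-dihydro-2H-indol-2-one (E/Z mixture, geometry left open) | CN(C)C=C1C(=O)N(C)c2cc(Br)c(Br)cc12 | intermediate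
9 | [(2,5,6-tribromo-1-methylindol-3-yl)methylidene]dimethylammonium dibromophosphate | C[N+](C)=Cc1c(Br)n(C)c2cc(Br)c(Br)cc12.[O-]P(=O)(Br)Br | intermediate
10 | 2,5,6-tribromo-1-methylindole-3-carbaldehyde | Cn1c(Br)c(C=O)c2cc(Br)c(Br)cc21 | target

## Step count and least certain steps

Total step count: 4. Longest linear sequence: 4 steps (1 → 3 → 7 → 8 → 10).

**Step 3 (key step).** Three processes are the most likely to go wrong:
- C–H cleavage at the bromine-flanked ortho carbon, which closes the ring in the wrong direction.
- One-electron oxidation of the electron-rich enamine by divalent copper, leading to oxidative dimerisation at the α-carbon.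
- Acid-promoted 6-endo attack of the arene on the β-carbon with loss of the amine.

Fallback: mark the closing carbon with iodine and close the same bond by a Heck reaction. The fallback sets out from 3. Electrophilic iodination (N-iodosuccinimide, MeCN, 0 °C to rt) should go to the free, unhindered ortho position and give 4,5-dibromo-2-iodo-N-methylaniline F1. Coupling of F1 with 4 (DCC, CH2Cl2) gives N-(4,5-dibromo-2-iodophenyl)-N-methylprop-2-ynamide F2. Addition of 5 in the same flask gives (E)-N-(4,5-dibromo-2-iodophenyl)-3-(dimethylamino)-N-methylprop-2-enamide F3. An intramolecular Heck reaction (Pd(OAc)2, PPh3, NaOAc, DMF, 80 °C) then closes the ring: zerovalent palladium adds to the C–I bond far faster than to the C–Br bonds, 5-exo-trig carbopalladation forms C3–C3a, and β-hydride elimination gives the exocyclic enamine. The fallback comes back to the route at 8.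

**Step 2.** The most likely problem is sluggish acylation of the electron-poor secondary aniline, so that conjugate addition to the activated triple bond and oligomerisation of activated propiolic acid compete. Fallback without the alkyne: from 3, acylation with (E)-3-ethoxyacryloyl chloride (NaHCO3, CH2Cl2/H2O) gives (E)-N-(3,4-dibromophenyl)-3-ethoxy-N-methylprop-2-enamide F4. Heating F4 with 5 in EtOH in a sealed tube exchanges the ethoxy group for the amine by addition–elimination at the β-carbon. The fallback comes back to the route at 7.

**Step 1.** The most likely problem is incomplete condensation of the weakly basic aniline with formaldehyde, or a second methylation. Fallback through the amide oxidation level: from 1, formylation with acetic formic anhydride (HCO2H, Ac2O, THF) gives N-(3,4-dibromophenyl)formamide F5, which is reduced with BH3·SMe2 (THF, reflux). The fallback comes back to the route at 3.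

## Further compounds

F1 | step 3 | 4,5-dibromo-2-iodo-N-methylaniline | CNc1cc(Br)c(Br)cc1I
F2 | step 3 | N-(4,5-dibromo-2-iodophenyl)-N-methylprop-2-ynamide | C#CC(=O)N(C)c1cc(Br)c(Br)cc1I
F3 | step 3 | (E)-N-(4,5-dibromo-2-iodophenyl)-3-(dimethylamino)-N-methylprop-2-enamide | CN(C)/C=C/C(=O)N(C)c1cc(Br)c(Br)cc1I
F4 | step 2 | (E)-N-(3,4-dibromophenyl)-3-ethoxy-N-methylprop-2-enamide | CCO/C=C/C(=O)N(C)c1ccc(Br)c(Br)c1
F5 | step 1 | N-(3,4-dibromophenyl)formamide | O=CNc1ccc(Br)c(Br)c1
A1 | alternative 1 | 1-methylindolin-2-one | CN1C(=O)Cc2ccccc21
A2 | alternative 1 | 2-bromo-1-methylindole-3-carbaldehyde | Cn1c(Br)c(C=O)c2ccccc21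
A3 | alternative 2 | 4,5-dibromobenzyne (4,5-dibromo-1,2-didehydrobenzene) | BrC1=CC#CC=C1Br
A4 | alternative 2 | methyl 2-(methylamino)-2-oxoacetate | CNC(=O)C(=O)OC
A5 | alternative 2 | 5,6-dibromo-1-methylindoline-2,3-dione | CN1C(=O)C(=O)c2cc(Br)c(Br)cc21
A6 | alternative 2 | 5,6-dibromo-1-methylindolin-2-one | CN1C(=O)Cc2cc(Br)c(Br)cc21
A7 | alternative 2 | 1,2,4,5-tetrabromobenzene | Brc1cc(Br)c(Br)cc1Br
A8 | alternative 2 | 4,5-dibromo-2-(trimethylsilyl)phenyl trifluoromethanesulfonate | C[Si](C)(C)c1cc(Br)c(Br)cc1OS(=O)(=O)C(F)(F)F
A9 | alternative 3 | 2-chloro-N-(3,4-dibromophenyl)-N-methylacetamide | CN(C(=O)CCl)c1ccc(Br)c(Br)c1
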